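The numbers of this flask were set for the occasion; the result is computed.

One charge, different vessels.

| flask | substrate | coupling partner | time | remark |
|---|---|---|---|---|
| amber | 0.20 mM (fed, over 3.00 s) | 1.20 equiv | 3.0 s | all but substrate at the start; substrate goes in evenly over 3.00 s, the run ends at 3.0 s |
| green | 0.20 mM | 1.20 equiv | 3.0 s | everything together in a closed stirred flask, run for 3.0 s |
| teal | 0.20 mM | 1.20 equiv (fed, over 3.00 s) | 3.0 s | all but coupling partner at the start; coupling partner goes in evenly over 3.00 s, the run ends at 3.0 s |
| grey | 0.20 mM | 1.20 equiv |  | a single well-mixed tank run continuously and read at steady state, 3.0 s in it on average |

    substrate + coupling partner → target (k1 = 780 L mol⁻¹ s⁻¹)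
    substrate → side product A (k2 = 0.0052 s⁻¹)
    2 substrate → side product B (k3 = 740 L mol⁻¹ s⁻¹)
    substrate + target ⇌ idle adduct, settled at all times (K4 = 64000 L mol⁻¹)

- percent here means substrate units held: one side product B or idle adduct counts as two
- what is said of target includes idle adduct
- two of one species on the left: rate k times its square, two consumed each time
- the stated concentrations are those of everything mixed, before any reaction; amounts are the same in each set-up
- the feed brings no volume worth counting
- in an amount of target, one idle adduct counts as one target
- run time (amber): 3.0 s

1. order of the set-ups by the amount of target at the outlet or at the end, in percent of the substrate put in, highest first (amber / green / teal / grey)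
2. amount of target at the outlet or at the end, in percent of the substrate put in, amber
3. amount of target at the outlet or at the end, in percent of the substrate put in, green
4. amount of target at the outlet or at the end, in percent of the substrate put in, teal
5. amount of target at the outlet or at the end, in percent of the substrate put in, grey

Two chemists dispute this. The first wants to feed substrate, since the step to side product B goes with the square of substrate. In green at the charge, that step uses substrate 1.58 times as fast as the coupling step does. With substrate held at half the charge, the ratio falls to 0.791, so she expects amber to lead.

The second works with the fraction left. Her quantity is the exposure: the coupling constant times the coupling partner times the time substrate and partner spend together 0.562. This is pseudo-first-order reckoning, with the partner taken as steady. The fraction of substrate that coupling leaves untouched, the other steps aside, is exp(−exposure) in a closed flask, and one over one plus the exposure in a tank.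

Green has the exposure 0.562, so this reckoning leaves 57.0 % of the substrate. Grey, with its average stay of 3.0 s, has the same exposure, but the reckoning leaves 64.0 %. In amber, fed substrate spends on average half the run in the flask. In teal, the partner stands on average at half its charge. Each therefore gets the exposure 0.281, which leaves about 75.5 %.

My own reckoning sides with her and stops at an order: green, grey, then amber and teal level. I put teal last as a judgement beyond the exposure: teal starts with no partner in it and its substrate at the full charge. These fractions are not yields, and I commit to no yield from them.

The forecast gives green > grey > amber > teal, with 18 % for amber, 25 % for green, 15.9 % for teal and 20.5 % for grey. Its ground: “Green wins because substrate and partner are both at full strength from the start”.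

The simulation gives green > grey > amber > teal, with 17.5 % in amber, 25.6 % in green, 13.6 % in teal and 20.5 % in grey, so the second chemist holds at 3.0 s. The first has her region later: at 30.0 s, amber holds 52.4 % target, more than the 49.7 % in green. Teal's exposure reckons 24.5 % of the substrate coupled, the other steps aside, and the target found in teal is 55.4 % of that figure. The neighbour is teal with 4.80 equiv of coupling partner. Its exposure is 1.12, so the reckoning gives 67.5 % coupled, and the same share of that figure gives 37.4 %. That neighbouring flask holds 35.5 % target.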